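**Strategy**

The route rests on cutting the C3–C4 bond of the butenolide (O1, C2 carbonyl, C3 methyl, C4 acyloxy, C5; side chain C6–C18). The target's E geometry places C7 cis to C4 across C5=C6, which is the arrangement of a six-membered lactone holding C4–C8. The precursor is therefore the 2-bromopropanoate of the enol of an (R)-5-methyl α-keto-δ-lactone. Reductive enolate formation and attack of C3 on the lactone carbonyl C4 closes the butenolide ring, opens the pyranone, frees the C8 hydroxyl for chain attachment, and passes on both the E alkene and the C7 stereocentre unchanged.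

Key step: step 8

Remark: keeping the CH2O carbon of (S)-1 as C8 and extending at the ester carbon gives the (R)-lactone and finally the (S) centre at C7 of the target; the descriptor changes only through CIP priorities, the spatial arrangement is the same throughout.
Remark: compound 9 is written as its enol tautomer, and 10 is used as the racemate because the C–Br centre is erased in step 8.
Remark: geranyl acetate cannot supply the furan ring, so it is brought in with furan-3-ylmethanol 20.

**Route**

Step 1
Reactants: 1 methyl (S)-3-hydroxy-2-methylpropanoate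
Product: 2 methyl (S)-3-(benzyloxy)-2-methylpropanoate
Conditions: BnOC(=NH)CCl3, TfOH (cat.), CH2Cl2/cyclohexane, 0 °C to rt
Reagents that add atoms: benzyl 2,2,2-trichloroacetimidate, N=C(OCc1ccccc1)C(Cl)(Cl)Cl
Why: Acid-catalysed O-benzylation with a trichloroacetimidate protects the primary alcohol without any base, so the stereocentre α to the ester is not at risk.

Step 2
Reactants: 2 methyl (S)-3-(benzyloxy)-2-methylpropanoate
Product: 3 (S)-3-(benzyloxy)-2-methylpropanal
Conditions: i-Bu2AlH (1.05 equiv), CH2Cl2, −78 °C; MeOH, aq. KNaC4H4O6 (tartrate)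
Reagents that add atoms: none
Why: Partial hydride reduction of the ester at low temperature stops at the aluminium hemiacetal, which releases the aldehyde on work-up; the aldehyde is used at once so that its α-stereocentre does not epimerise.

Step 3
Reactants: 3 (S)-3-(benzyloxy)-2-methylpropanal; 4 ethyl (triphenylphosphoranylidene)acetate
Product: 5 ethyl (R,E)-5-(benzyloxy)-4-methylpent-2-enoate
Conditions: CH2Cl2, rt
Reagents that add atoms: none
Why: Wittig olefination with a stabilised ylide is mild enough to leave the α-stereocentre intact and adds the two carbons that become C5 and C4; the alkene geometry is irrelevant because it is hydrogenated next.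

Step 4
Reactants: 5 ethyl (R,E)-5-(benzyloxy)-4-methylpent-2-enoate
Product: 7 (R)-5-methyltetrahydro-2H-pyran-2-one, via hydroxy ester 6 (not isolated)
Conditions: H2 (1 atm), Pd/C, EtOH, rt; filter; TsOH·H2O (cat.), toluene, 50 °C
Reagents that add atoms: none
Why: Catalytic hydrogenation saturates the alkene and hydrogenolyses the benzyl ether in one operation, and acid-catalysed lactonisation of the δ-hydroxy ester then closes the six-membered lactone.

Step 5
Reactants: 7 (R)-5-methyltetrahydro-2H-pyran-2-one
Product: 8 (5R)-3-hydroxy-5-methyltetrahydro-2H-pyran-2-one (both C3 epimers)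
Conditions: NaN(SiMe3)2, THF, −78 °C; 2-(phenylsulfonyl)-3-phenyloxaziridine, −78 °C; AcOH
Reagents that add atoms: 2-(phenylsulfonyl)-3-phenyloxaziridine, O=S(=O)(c1ccccc1)N1OC1c1ccccc1
Why: Enolate α-hydroxylation with an N-sulfonyloxaziridine puts oxygen on the carbon that becomes C5; the new C3 centre of the lactone is not controlled, which does not matter because it is oxidised in step 6, and the methyl-bearing centre is remote from the enolate.

Step 6
Reactants: 8 (5R)-3-hydroxy-5-methyltetrahydro-2H-pyran-2-one
Product: 9 (R)-3-hydroxy-5-methyl-5,6-dihydro-2H-pyran-2-one (enol form of the α-keto-δ-lactone)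
Conditions: 1,1,1-triacetoxy-1,1-dihydro-1,2-benziodoxol-3(1H)-one (DMP), CH2Cl2, 0 °C to rt; non-aqueous work-up
Reagents that add atoms: none
Why: Hypervalent-iodine oxidation of the secondary α-hydroxy lactone gives the 2,3-dioxo lactone, which should rest as its conjugated enol with the double bond between the future C5 and C6; the methyl-bearing carbon is not an enolisable position.

Step 7
Reactants: 9 (R)-3-hydroxy-5-methyl-5,6-dihydro-2H-pyran-2-one; 10 2-bromopropanoyl bromide (racemic)
Product: 11 (R)-5-methyl-2-oxo-5,6-dihydro-2H-pyran-3-yl 2-bromopropanoate (both epimers at the CHBr carbon)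
Conditions: 2,6-lutidine, CH2Cl2, −40 to 0 °C
Reagents that add atoms: none
Why: O-acylation of the acidic enol with an acyl bromide and a hindered pyridine base gives the enol ester; the CHBr centre comes racemic from the reagent and disappears in step 8.

Step 8
Reactants: 11 (R)-5-methyl-2-oxo-5,6-dihydro-2H-pyran-3-yl 2-bromopropanoate
Product: 13 (E)-4-hydroxy-5-[(2R)-3-hydroxy-2-methylpropylidene]-3-methylfuran-2(5H)-one, via samarium enolate 12 (not isolated)
Conditions: SmI2 (2.2 equiv), THF, −78 °C (slow addition of 11), then −40 °C; 0.5 M HCl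
Reagents that add atoms: none
Why: Proposed new method: SmI2 (two equivalents) reduces the C–Br bond of 11 to the trivalent samarium enolate 12, whose carbon C3 adds to the lactone carbonyl C4 through a six-membered samarium-bridged array, and the tetrahedral adduct collapses by expelling the ring oxygen on C8, so the pyranone opens while the butenolide closes and the old lactone C=O oxygen ends as the 4-OH of the tetronic acid. The closest known reaction types are the Dieckmann condensation of α-acyloxy esters and acyloxy acrylates to tetronic and 5-ylidene tetronic acids and the intramolecular samarium Reformatsky reaction. The one ring formed (O1, C2, C3, C4, C5) closes in a 5-exo-trig mode with the enolate double bond inside the new ring (5-enolendo-exo-trig), the mode through which tetronic acid Dieckmann closures are known to run. No stereocentre is made: C7 is carried through because the medium is neutral and its hydrogen is never exposed to base, and the E geometry follows from the ring, since C4 and C7 are cis on the endocyclic C5=C6 bond of 11 and O1 must therefore end trans to C7. The step needs chemoselectivity for addition to C4 over loss of methylketene from the enolate, over simple protonation and over 5-endo attack at C6; the short tether, the oxophilic samarium holding enolate and carbonyl together and slow addition of 11 to SmI2 at −78 °C should secure it.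

Step 9
Reactants: 13 (E)-4-hydroxy-5-[(2R)-3-hydroxy-2-methylpropylidene]-3-methylfuran-2(5H)-one
Product: 14 (E)-5-[(2R)-3-hydroxy-2-methylpropylidene]-4-methoxy-3-methylfuran-2(5H)-one
Conditions: Me3SiCHN2, toluene/MeOH, 0 °C
Reagents that add atoms: (trimethylsilyl)diazomethane, C[Si](C)(C)C=[N+]=[N-]
Why: Diazoalkane O-methylation acts only on the acidic tetronic acid hydroxyl (a vinylogous carboxylic acid) and leaves the primary alcohol free; any 2-methoxy regioisomer would be removed by chromatography.

Step 10
Reactants: 14 (E)-5-[(2R)-3-hydroxy-2-methylpropylidene]-4-methoxy-3-methylfuran-2(5H)-one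
Product: 15 (E)-5-[(2R)-3-iodo-2-methylpropylidene]-4-methoxy-3-methylfuran-2(5H)-one
Conditions: PPh3, I2, imidazole, CH2Cl2, 0 °C, dark (14 added to the preformed reagent)
Reagents that add atoms: iodine, II
Why: Appel iodination converts the primary alcohol into the iodide under neutral conditions; the adjacent stereocentre takes no part in the substitution, and preforming the reagent keeps free iodine away from the ylidene.

Step 11
Reactants: 16 geranyl acetate
Product: 18 (2E,6E)-3,7-dimethyl-8-oxoocta-2,6-dien-1-yl acetate, via 8-hydroxygeranyl acetate 17 (not isolated)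
Conditions: SeO2 (cat.), t-BuOOH, salicylic acid (cat.), CH2Cl2, rt; aqueous wash; MnO2, CH2Cl2, rt
Reagents that add atoms: tert-butyl hydroperoxide, CC(C)(C)OO (oxygen relayed through catalytic SeO2)
Why: Allylic oxidation with SeO2 (ene reaction, then 2,3-sigmatropic shift) attacks the E methyl group of the terminal trisubstituted alkene, and MnO2 oxidation of the crude allylic alcohol funnels alcohol and any aldehyde already formed into the single E enal.

Step 12
Reactants: 18 (2E,6E)-3,7-dimethyl-8-oxoocta-2,6-dien-1-yl acetate
Product: 19 (2E,6E)-3,7-dimethylnona-2,6,8-trien-1-yl acetate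
Conditions: Ph3PCH3Br, n-BuLi, THF, 0 °C; then 18, −78 to 0 °C
Reagents that add atoms: methyltriphenylphosphonium bromide, C[P+](c1ccccc1)(c1ccccc1)c1ccccc1.[Br-]
Why: Wittig methylenation of the enal with one equivalent of the non-stabilised ylide at low temperature is much faster than attack on the acetate and supplies the carbon that becomes C9 without touching the 6E alkene.

Step 13
Reactants: 20 furan-3-ylmethanol
Product: 21 3-(chloromethyl)furan
Conditions: SOCl2, pyridine, Et2O, 0 °C
Reagents that add atoms: thionyl chloride, O=S(Cl)Cl
Why: Chlorodehydroxylation through the chlorosulfite converts the primary furylmethyl alcohol into the chloride, which is used at once as an ethereal solution because it is volatile and labile.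

Step 14
Reactants: 21 3-(chloromethyl)furan; 19 (2E,6E)-3,7-dimethylnona-2,6,8-trien-1-yl acetate
Product: 23 3-[(3E,7E)-4,8-dimethyldeca-3,7,9-trien-1-yl]furan, via furylmethyl Grignard reagent 22 (not isolated)
Conditions: Mg, THF, 0 °C (slow addition of 21); then 19, Li2CuCl4 (5 mol %), THF, −20 to 0 °C
Reagents that add atoms: none
Why: Copper-catalysed cross-coupling of a Grignard reagent with a primary allylic acetate should take place at the α-carbon with retention of the 2E alkene, because γ-attack would build a quaternary centre, and copper catalysis makes furan-3-ylmethyl Grignard reagents couple through the exocyclic carbon.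

Step 15
Reactants: 23 3-[(3E,7E)-4,8-dimethyldeca-3,7,9-trien-1-yl]furan
Product: 25 (3E,7E)-10-(furan-3-yl)-3,7-dimethyldeca-3,7-dien-1-ol, via alkylborane 24 (not isolated)
Conditions: 9-BBN, THF, 0 °C to rt; NaOH, H2O2, 0 °C
Reagents that add atoms: hydrogen peroxide, OO
Why: Hydroboration–oxidation with a bulky dialkylborane is selective for the monosubstituted terminal alkene of the diene over the trisubstituted alkenes and the furan, and places the hydroxyl on the terminal carbon (anti-Markovnikov), the future C9.

Step 16
Reactants: 25 (3E,7E)-10-(furan-3-yl)-3,7-dimethyldeca-3,7-dien-1-ol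
Product: 26 3-[(3E,7E)-10-bromo-4,8-dimethyldeca-3,7-dien-1-yl]furan
Conditions: CBr4, PPh3, CH2Cl2, 0 °C
Reagents that add atoms: carbon tetrabromide, BrC(Br)(Br)Br
Why: Appel bromination turns the primary homoallylic alcohol into the bromide under neutral conditions that spare the furan and the trisubstituted alkenes.

Step 17
Reactants: 26 3-[(3E,7E)-10-bromo-4,8-dimethyldeca-3,7-dien-1-yl]furan; 15 (E)-5-[(2R)-3-iodo-2-methylpropylidene]-4-methoxy-3-methylfuran-2(5H)-one
Product: 28 (E)-5-[(2S,6E,10E)-13-(furan-3-yl)-2,6,10-trimethyltrideca-6,10-dien-1-ylidene]-4-methoxy-3-methylfuran-2(5H)-one, via homoallyl Grignard reagent 27 (not isolated)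
Conditions: Mg, THF, rt; then 15, Li2CuCl4 (5 mol %), NMP, THF, −30 to 0 °C (slow addition of 27)
Reagents that add atoms: none
Why: Copper-catalysed sp3–sp3 cross-coupling of a primary alkyl Grignard reagent with a primary alkyl iodide, a standard way to extend β-methyl-branched chains, should outrun addition to the weakly electrophilic vinylogous carbonate carbonyl at low temperature, and the C7 centre is not involved in making the C8–C9 bond.

Step 18
Reactants: 28 (E)-5-[(2S,6E,10E)-13-(furan-3-yl)-2,6,10-trimethyltrideca-6,10-dien-1-ylidene]-4-methoxy-3-methylfuran-2(5H)-one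
Product: 29 (E)-5-[(2S,6E,10E)-13-(furan-3-yl)-2,6,10-trimethyltrideca-6,10-dien-1-ylidene]-4-hydroxy-3-methylfuran-2(5H)-one
Conditions: LiCl, DMSO, 50 °C; dilute HCl
Reagents that add atoms: none
Why: Nucleophilic (SN2) demethylation of the vinylogous methyl carbonate by chloride, with the tetronate as leaving group, frees the tetronic acid without acid or oxidant, so the furan, the alkenes and the E ylidene should be tolerated.

Step 19
Reactants: 29 (E)-5-[(2S,6E,10E)-13-(furan-3-yl)-2,6,10-trimethyltrideca-6,10-dien-1-ylidene]-4-hydroxy-3-methylfuran-2(5H)-one; 30 stearoyl chloride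
Product: 31 (2E)-2-[(2S,6E,10E)-13-(furan-3-yl)-2,6,10-trimethyltrideca-6,10-dien-1-ylidene]-4-methyl-5-oxo-2,5-dihydrofuran-3-yl octadecanoate (CNP0018186.1)
Conditions: Et3N, CH2Cl2, 0 °C
Reagents that add atoms: none
Why: O-acylation of the tetronic acid with an acyl chloride and an amine base gives the 4-acyloxy butenolide; C-acylation is blocked because C3 already carries the methyl group.

**Compound list**

1 | methyl (S)-3-hydroxy-2-methylpropanoate | COC(=O)[C@@H](C)CO | starting material
2 | methyl (S)-3-(benzyloxy)-2-methylpropanoate | COC(=O)[C@@H](C)COCc1ccccc1 | intermediate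
3 | (S)-3-(benzyloxy)-2-methylpropanal | O=C[C@@H](C)COCc1ccccc1 | intermediate
4 | ethyl (triphenylphosphoranylidene)acetate | CCOC(=O)C=P(c1ccccc1)(c1ccccc1)c1ccccc1 | starting material
5 | ethyl (R,E)-5-(benzyloxy)-4-methylpent-2-enoate | CCOC(=O)/C=C/[C@@H](C)COCc1ccccc1 | intermediate
6 | ethyl (R)-5-hydroxy-4-methylpentanoate | CCOC(=O)CC[C@@H](C)CO | intermediate
7 | (R)-5-methyltetrahydro-2H-pyran-2-one | O=C1CC[C@@H](C)CO1 | intermediate
8 | (5R)-3-hydroxy-5-methyltetrahydro-2H-pyran-2-one (both C3 epimers) | OC1C[C@@H](C)COC1=O | intermediate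
9 | (R)-3-hydroxy-5-methyl-5,6-dihydro-2H-pyran-2-one | OC1=C[C@@H](C)COC1=O | intermediate
10 | 2-bromopropanoyl bromide (racemic) | CC(Br)C(Br)=O | starting material
11 | (R)-5-methyl-2-oxo-5,6-dihydro-2H-pyran-3-yl 2-bromopropanoate (both CHBr epimers) | CC(Br)C(=O)OC1=C[C@@H](C)COC1=O | intermediate
12 | diiodosamarium enolate of the propanoate ester of 9 (trivalent samarium) | CC=C(O[Sm](I)I)OC1=C[C@@H](C)COC1=O | intermediate
13 | (E)-4-hydroxy-5-[(2R)-3-hydroxy-2-methylpropylidene]-3-methylfuran-2(5H)-one | OC1=C(C)C(=O)O/C1=C/[C@@H](C)CO | intermediate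
14 | (E)-5-[(2R)-3-hydroxy-2-methylpropylidene]-4-methoxy-3-methylfuran-2(5H)-one | COC1=C(C)C(=O)O/C1=C/[C@@H](C)CO | intermediate
15 | (E)-5-[(2R)-3-iodo-2-methylpropylidene]-4-methoxy-3-methylfuran-2(5H)-one | COC1=C(C)C(=O)O/C1=C/[C@@H](C)CI | intermediate
16 | geranyl acetate | CC(C)=CCC/C(C)=C/COC(C)=O | starting material
17 | (2E,6E)-8-hydroxy-3,7-dimethylocta-2,6-dien-1-yl acetate | OC/C(C)=C/CC/C(C)=C/COC(C)=O | intermediate
18 | (2E,6E)-3,7-dimethyl-8-oxoocta-2,6-dien-1-yl acetate | O=C/C(C)=C/CC/C(C)=C/COC(C)=O | intermediate
19 | (2E,6E)-3,7-dimethylnona-2,6,8-trien-1-yl acetate | C=C/C(C)=C/CC/C(C)=C/COC(C)=O | intermediate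
20 | furan-3-ylmethanol | OCc1ccoc1 | starting material
21 | 3-(chloromethyl)furan | ClCc1ccoc1 | intermediate
22 | (furan-3-ylmethyl)magnesium chloride | Cl[Mg]Cc1ccoc1 | intermediate
23 | 3-[(3E,7E)-4,8-dimethyldeca-3,7,9-trien-1-yl]furan | C=C/C(C)=C/CC/C(C)=C/CCc1ccoc1 | intermediate
24 | 9-[(3E,7E)-10-(furan-3-yl)-3,7-dimethyldeca-3,7-dien-1-yl]-9-borabicyclo[3.3.1]nonane | C1CC2CCCC(C1)B2CC/C(C)=C/CC/C(C)=C/CCc1ccoc1 | intermediate
25 | (3E,7E)-10-(furan-3-yl)-3,7-dimethyldeca-3,7-dien-1-ol | OCC/C(C)=C/CC/C(C)=C/CCc1ccoc1 | intermediate
26 | 3-[(3E,7E)-10-bromo-4,8-dimethyldeca-3,7-dien-1-yl]furan | BrCC/C(C)=C/CC/C(C)=C/CCc1ccoc1 | intermediate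
27 | [(3E,7E)-10-(furan-3-yl)-3,7-dimethyldeca-3,7-dien-1-yl]magnesium bromide | Br[Mg]CC/C(C)=C/CC/C(C)=C/CCc1ccoc1 | intermediate
28 | (E)-5-[(2S,6E,10E)-13-(furan-3-yl)-2,6,10-trimethyltrideca-6,10-dien-1-ylidene]-4-methoxy-3-methylfuran-2(5H)-one | COC1=C(C)C(=O)O/C1=C/[C@@H](C)CCC/C(C)=C/CC/C(C)=C/CCc1ccoc1 | intermediate
29 | (E)-5-[(2S,6E,10E)-13-(furan-3-yl)-2,6,10-trimethyltrideca-6,10-dien-1-ylidene]-4-hydroxy-3-methylfuran-2(5H)-one | OC1=C(C)C(=O)O/C1=C/[C@@H](C)CCC/C(C)=C/CC/C(C)=C/CCc1ccoc1 | intermediate
30 | stearoyl chloride | CCCCCCCCCCCCCCCCCC(Cl)=O | starting material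
31 | (2E)-2-[(2S,6E,10E)-13-(furan-3-yl)-2,6,10-trimethyltrideca-6,10-dien-1-ylidene]-4-methyl-5-oxo-2,5-dihydrofuran-3-yl octadecanoate (CNP0018186.1) | CCCCCCCCCCCCCCCCCC(=O)OC1=C(C)C(=O)O/C1=C/[C@@H](C)CCC/C(C)=C/CC/C(C)=C/CCc1ccoc1 | target

**Step count**

Total: 19 steps. Longest linear sequence: 13 steps (steps 1–10, then 17–19); the tail branch (steps 11–16) joins at step 17.

**Steps most likely to fail**

Step 8 (the proposed new method). The samarium enolate may break down to methylketene and the enolate of 9, or be protonated to the simple propanoate, faster than it adds to C4. The fallback uses known chemistry and sets out from 9. O-Acylation with propanoyl chloride and 2,6-lutidine should give (R)-5-methyl-2-oxo-5,6-dihydro-2H-pyran-3-yl propanoate F1. Deprotonation of F1 with LiN(SiMe3)2 (2.2 equiv, THF, −78 °C) followed by an acid quench is a Dieckmann condensation of the kind established for acyloxy acrylates. It uses a different precursor and a different way of making the enolate, forms the same C3–C4 bond inside the same ring template, and comes back to the route at 13. Its price is contact of the hydrogen on C7 with a strong base, so the enantiomeric purity of 13 would have to be checked.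

Step 17. The Grignard reagent may add to the lactone carbonyl, or substitution at the β-branched iodide may be too slow, so that reduction or elimination of 15 takes over. The fallback sets out from 23 and 15. Hydroboration of 23 with 9-BBN gives the alkylborane 24, which is not oxidised but used directly in a palladium-catalysed B-alkyl Suzuki–Miyaura coupling with 15 (Pd(OAc)2, PCy3, K3PO4·H2O, THF, rt). This comes back to the route at 28, avoids any carbonyl-reactive organometallic, and makes the oxidation half of step 15 and step 16 unnecessary.

Step 6. The α-dicarbonyl lactone may be hydrated, ring-opened or self-condensed during the oxidation and its isolation. The fallback sets out from 7. Condensation with tert-butoxybis(dimethylamino)methane (toluene, 80 °C) should give (R,E)-3-[(dimethylamino)methylene]-5-methyltetrahydro-2H-pyran-2-one F2. The enamine double bond of F2 is then cleaved by singlet oxygen (O2, hν, tetraphenylporphyrin, CH2Cl2, −78 °C), a known route from enamino lactones to α-keto lactones that runs under neutral, anhydrous conditions and leaves only DMF. The route is rejoined at 9, which can be acylated in the same flask, and steps 5 and 6 are bypassed.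

**Further compounds**

F1 | step 8 | (R)-5-methyl-2-oxo-5,6-dihydro-2H-pyran-3-yl propanoate | CCC(=O)OC1=C[C@@H](C)COC1=O
F0 | step 17 | none | none
F2 | step 6 | (R,E)-3-[(dimethylamino)methylene]-5-methyltetrahydro-2H-pyran-2-one | CN(C)/C=C1\C[C@@H](C)COC1=O
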